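At early times none of the reagent is dissolved, so the gas crosses at its ceiling r, the transfer coefficient times the saturation concentration, 6.91 mM h⁻¹; dissolved reagent can only lower that rate.

    gas ⇌ reagent, rate k1*(csat - [reagent]) (k1 = 8.0 × 10⁻⁵ s⁻¹, csat = 24 mM)
    starting material + reagent → other mono adduct + released group (k2 = 0.0030 L mol⁻¹ s⁻¹)
    released group → by-product carried off (k3 = 1.9 × 10⁻⁵ s⁻¹)
    reagent + single product → double product + released group (k4 = 0.0069 L mol⁻¹ s⁻¹)
    starting material + reagent → single product + released group (k5 = 0.0049 L mol⁻¹ s⁻¹)
    reagent + other mono adduct → double product + released group (k6 = 0.0080 L mol⁻¹ s⁻¹)
    reagent + released group ⇌ idle adduct, settled at all times (K7 = 1600 L mol⁻¹)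

starting material 0.40 M (fed, over 8.0 h); gas 24 mM (held); time 4.0 d

- part of the starting material that has reacted at 4.0 d
- share of the unused reagent that is free and not bound as idle adduct, at 4.0 d

- what is said of released group includes idle adduct
- at the start none of reagent is dissolved
- run time (flask): 4.0 d

Reagent facing the whole charge, as if it were there at once, has a half-life of 0.098 h by step 5 alone and 0.0609 h by steps 2 and 5 together, shorter than the crossing's own 2.41 h, so we treat the crossing as the rate-limiting step. We therefore carry one quantity: the gas allowance, what the ceiling delivers by the asked time per starting material charged, x = 1.66. But each starting material has 2 places to fill, and the constants of the first and second fillings are similar, so we take them as equal and work with what is left. After an exposure τ, the open places per charge are (2+τ)e^−τ = 2 − x. This gives τ = 2.60, so 7.42% of the starting material is left and c is about 92.6%, with nothing yet counted as idle adduct.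

For fr, the free share is one over one plus K times free released group, K being the balance constant. Carrying-off has a half-life of 0.422 d, shorter than the run, so as a first estimate, with the uptake into idle adduct not counted, we set free released group at r over its rate constant, 0.101 M, which puts fr at about 0.615%. Growing idle adduct takes up released group, so we hold this as a low estimate of fr.

The forecast says 88% and 0.9%, on the ground that “Gas transfer limits the run”; our c is higher.

The simulation gives 82.8% and 0.924%. Reagent in products, idle adduct and free solution comes to 0.644 M, an average of 6.71 mM h⁻¹, just under the ceiling. Of this, 0.110 M stands as idle adduct. The neighbour flask charged with 1.0 M has x = 0.664, and its conversion stays below that, at 48.1%.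

The numbers were drawn at random within sensible limits.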